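Everything rests on disconnecting the C9–C10 bond of ring B (labdane numbering). The key step exploits two features: ring A (C2 carbinol, C4 gem-dimethyl, C10 methyl) is the actinol ring, and C9 lies between C8 and C11, which can be a ketone and an ester. The precursor is therefore a ring-A cyclohexene with the tetrasubstituted C5=C10 alkene, a C2 silyl ether and a C6–C7 tether on C5 ending in a β-keto ester. One Lewis-acid operation protonates C5 and joins the enolised C9 to C10, closing ring B as a trans-decalin and setting C5, C9 and C10 under control of C2.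

Key step: step 5

Remark on numbering: bicyclic compounds carry labdane numbers (ring A: C1–C5 and C10; ring B: C5–C10; side chain C11–C16; C17 on C8; C18 and C19 on C4; C20 on C10). α is the face opposite C20. TBDPS = tert-butyldiphenylsilyl. The target SMILES is read as (2R,5S,9S,10S) with an axial 2β-acetate and a 13Z alkene.

Assumption: (4R,6R)-actinol and the THF solution of (3-ethoxy-3-oxopropyl)zinc bromide are bought; ethyl (Z)-3-iodobut-2-enoate is made in step 10.

Step 1
Reactants: 1 (4R,6R)-actinol, i.e. (4R,6R)-4-hydroxy-2,2,6-trimethylcyclohexan-1-one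
Product: 2 (4R,6R)-4-(TBDPS-oxy)-2,2,6-trimethylcyclohexan-1-one
Conditions: TBDPSCl, imidazole, DMF, rt
Reagents that add atoms: tert-butyl(chloro)diphenylsilane, CC(C)(C)[Si](Cl)(c1ccccc1)c1ccccc1
Why: Imidazole-promoted silyl ether formation at the only hydroxyl; the bulky TBDPS group is chosen because it should survive SnCl4 and, unlike an acyl group, cannot capture the later C10 cation through a carbonyl oxygen.

Step 2
Reactants: 2 (4R,6R)-4-(TBDPS-oxy)-2,2,6-trimethylcyclohexan-1-one
Product: 4 (4R)-4-(TBDPS-oxy)-2,6,6-trimethylcyclohex-1-en-1-yl trifluoromethanesulfonate, via potassium enolate 3 (not isolated)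
Conditions: KN(SiMe3)2, THF, −78 °C; then PhNTf2, −78 → 0 °C
Reagents that add atoms: N-phenylbis(trifluoromethanesulfonimide), O=S(=O)(N(c1ccccc1)S(=O)(=O)C(F)(F)F)C(F)(F)F
Why: Enol triflate formation: the ketone can enolise only towards the methyl-bearing carbon because the other α-carbon is quaternary, so one tetrasubstituted enolate forms and is O-sulfonylated; the old C6 stereocentre is erased on purpose and the silyloxy carbon is untouched.

Step 3
Reactants: 4 (4R)-4-(TBDPS-oxy)-2,6,6-trimethylcyclohex-1-en-1-yl trifluoromethanesulfonate; 5 (3-ethoxy-3-oxopropyl)zinc bromide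
Product: 6 ethyl 3-[(4R)-4-(TBDPS-oxy)-2,6,6-trimethylcyclohex-1-en-1-yl]propanoate
Conditions: PdCl2(dppf) (5 mol %), THF/NMP, 60 °C
Reagents that add atoms: none
Why: Negishi sp2–sp3 coupling: zerovalent palladium inserts into the enol triflate, the ester-bearing alkylzinc transmetalates readily, and the wide-bite-angle dppf ligand should favour reductive elimination over β-hydride loss, so C6–C8 are attached with the alkene position fixed by the triflate.

Step 4
Reactants: 6 ethyl 3-[(4R)-4-(TBDPS-oxy)-2,6,6-trimethylcyclohex-1-en-1-yl]propanoate; 7 methyl acetate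
Product: 9 methyl 5-[(4R)-4-(TBDPS-oxy)-2,6,6-trimethylcyclohex-1-en-1-yl]-3-oxopentanoate, via lithium enolate of methyl acetate 8 (not isolated)
Conditions: 7 (3 equiv), LiN(iPr)2, THF, −78 °C; then 6, −78 → −30 °C; then AcOH
Reagents that add atoms: none
Why: Crossed Claisen condensation: the preformed ester enolate acylates on the unhindered ethyl ester, and deprotonation of the β-keto ester product by excess enolate drives the reaction and protects the product until the cold acidic quench.

Step 5
Reactants: 9 methyl 5-[(4R)-4-(TBDPS-oxy)-2,6,6-trimethylcyclohex-1-en-1-yl]-3-oxopentanoate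
Product: 10 methyl 2α-(TBDPS-oxy)-8-oxo-12,13,14,15,16,17-hexanorlabdan-11-oate
Conditions: SnCl4 (2.5 equiv), CH2Cl2, 0 °C → rt; aq. NaHCO3
Reagents that add atoms: none
Why: SnCl4 binds the β-keto ester as its chelated enol and the acid so released protonates C5 of the tetrasubstituted C5=C10 alkene; the tertiary C10 cation is then captured by the enol carbon C9, so the step is a net isomerisation that forms only the C9–C10 bond. The closest known reaction type is the Lewis-acid cation–olefin cyclisation of olefinic β-keto esters, established for the dihydro-β-ionone-derived keto ester lacking the C2 oxygen. Ring B closes in a 6-endo mode through a chair in which C4 and C1 are equatorial on the forming ring, which places H-5 and the C10 methyl trans-diaxial and so sets C5 and C10 as a trans-decalin, while C9 settles by enolisation as the equatorial ester. The absolute sense is controlled by C2: protonation is reversible, and closure through the ring-A chair with the silyloxy group equatorial is preferred because the alternative chair puts it syn-diaxial to the axial C4 methyl and the C10 methyl, so C20 ends trans to the C2 oxygen. The step therefore needs face selectivity at C5=C10 and carbon rather than oxygen capture of the cation; the first comes from the C2 stereocentre acting together with the C4 gem-dimethyl group, the second from tin chelation and the reversibility of O-alkylation in the acidic medium.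

Step 6
Reactants: 10 methyl 2α-(TBDPS-oxy)-8-oxo-12,13,14,15,16,17-hexanorlabdan-11-oate
Product: 11 methyl 8,8-(ethylenedioxy)-2α-(TBDPS-oxy)-12,13,14,15,16,17-hexanorlabdan-11-oate
Conditions: HOCH2CH2OH, p-TsOH (cat.), benzene, reflux, Dean–Stark
Reagents that add atoms: ethylene glycol, OCCO
Why: Acid-catalysed ketalisation with azeotropic removal of water masks the C8 ketone and stops enolisation towards C9; the TBDPS ether should tolerate catalytic sulfonic acid in a non-aqueous medium.

Step 7
Reactants: 11 methyl 8,8-(ethylenedioxy)-2α-(TBDPS-oxy)-12,13,14,15,16,17-hexanorlabdan-11-oate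
Product: 12 8,8-(ethylenedioxy)-2α-(TBDPS-oxy)-12,13,14,15,16,17-hexanorlabdan-11-ol
Conditions: LiAlH4, THF, 0 °C
Reagents that add atoms: none
Why: Hydride reduction of the ester to the primary C11 alcohol; ketal and silyl ether are inert to LiAlH4 at this temperature.

Step 8
Reactants: 12 8,8-(ethylenedioxy)-2α-(TBDPS-oxy)-12,13,14,15,16,17-hexanorlabdan-11-ol
Product: 13 8,8-(ethylenedioxy)-2α-(TBDPS-oxy)-12,13,14,15,16,17-hexanorlabdan-11-al
Conditions: Dess–Martin periodinane, pyridine, CH2Cl2, rt
Reagents that add atoms: none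
Why: Dess–Martin oxidation of the hindered primary alcohol under buffered conditions that spare the ketal; the equatorial C9 configuration is the thermodynamically preferred one and should persist.

Step 9
Reactants: 13 8,8-(ethylenedioxy)-2α-(TBDPS-oxy)-12,13,14,15,16,17-hexanorlabdan-11-al
Product: 14 8,8-(ethylenedioxy)-2α-(TBDPS-oxy)-13,14,15,16,17-pentanorlabd-11-ene
Conditions: Ph3PCH3Br, KOtBu, THF, 0 °C → rt
Reagents that add atoms: methyltriphenylphosphonium bromide, C[P+](c1ccccc1)(c1ccccc1)c1ccccc1.[Br-]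
Why: Wittig methylenation of the aldehyde supplies C12 as a vinyl terminus; addition of the unstabilised ylide should outrun enolisation, and C9 is in any case in its stable configuration.

Step 10
Reactants: 15 ethyl but-2-ynoate
Product: 16 ethyl (Z)-3-iodobut-2-enoate
Conditions: NaI, AcOH, 115 °C
Reagents that add atoms: sodium iodide, [Na+].[I-]
Why: Conjugate hydroiodination of the ynoate: iodide adds to C3 and the proton is delivered anti, which should give the Z isomer with iodine cis to the ester.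

Step 11
Reactants: 14 8,8-(ethylenedioxy)-2α-(TBDPS-oxy)-13,14,15,16,17-pentanorlabd-11-ene; 16 ethyl (Z)-3-iodobut-2-enoate
Product: 18 ethyl 8,8-(ethylenedioxy)-2α-(TBDPS-oxy)-17-norlabd-13Z-en-15-oate, via B-alkyl-9-BBN adduct 17 (not isolated)
Conditions: 9-BBN, THF, rt; then 16, PdCl2(dppf) (5 mol %), AsPh3, Cs2CO3, DMF/H2O, rt
Reagents that add atoms: none
Why: Anti-Markovnikov hydroboration of the only alkene followed by B-alkyl Suzuki–Miyaura coupling, which retains the geometry of the iodoenoate, forms C12–C13 and should deliver the 13Z enoate with C12 cis to the ester.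

Step 12
Reactants: 18 ethyl 8,8-(ethylenedioxy)-2α-(TBDPS-oxy)-17-norlabd-13Z-en-15-oate
Product: 19 ethyl 2α-(TBDPS-oxy)-8-oxo-17-norlabd-13Z-en-15-oate
Conditions: 1 M HCl, THF, rt → 40 °C
Reagents that add atoms: water, O
Why: Acid hydrolysis of the dioxolane returns the C8 ketone; it is placed before the acid-sensitive exocyclic alkene exists, and the TBDPS ether, the enoate and the equatorial C9 centre should be unaffected.

Step 13
Reactants: 19 ethyl 2α-(TBDPS-oxy)-8-oxo-17-norlabd-13Z-en-15-oate
Product: 20 ethyl 2α-(TBDPS-oxy)labda-8(17),13Z-dien-15-oate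
Conditions: Zn, CH2Br2, TiCl4, THF, −40 → 5 °C (aged reagent); then 19, CH2Cl2, rt
Reagents that add atoms: dibromomethane, BrCBr
Why: Takai–Lombardo methylenation transfers CH2 to the hindered, enolisable C8 ketone under non-basic conditions, so C9 is not epimerised, the Z enoate is not isomerised and the ester is left alone.

Step 14
Reactants: 20 ethyl 2α-(TBDPS-oxy)labda-8(17),13Z-dien-15-oate
Product: 21 ethyl 2α-hydroxylabda-8(17),13Z-dien-15-oate
Conditions: Bu4NF, THF, rt
Reagents that add atoms: none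
Why: Fluoride cleavage of the silyl ether frees the equatorial 2α-alcohol once its directing role is over.

Step 15
Reactants: 21 ethyl 2α-hydroxylabda-8(17),13Z-dien-15-oate
Product: 22 ethyl 2-oxolabda-8(17),13Z-dien-15-oate
Conditions: Dess–Martin periodinane, pyridine, CH2Cl2, rt
Reagents that add atoms: none
Why: Dess–Martin oxidation to the C2 ketone; its neighbours C1 and C3 are methylenes next to quaternary carbons, so no stereocentre can be lost by enolisation.

Step 16
Reactants: 22 ethyl 2-oxolabda-8(17),13Z-dien-15-oate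
Product: 23 ethyl 2β-hydroxylabda-8(17),13Z-dien-15-oate
Conditions: NaBH4, EtOH, 0 °C
Reagents that add atoms: none
Why: Substrate-controlled ketone reduction: the β-face of C2 is blocked by the syn-axial C20 and C19 methyl groups, so hydride should enter from the α-face and give the axial 2β-alcohol, while the conjugated ester is not reduced.

Step 17
Reactants: 23 ethyl 2β-hydroxylabda-8(17),13Z-dien-15-oate
Product: 24 2β-hydroxylabda-8(17),13Z-dien-15-oic acid
Conditions: LiOH, THF/MeOH/H2O, 45 °C; then cold 1 M HCl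
Reagents that add atoms: lithium hydroxide, [Li+].[OH-]
Why: Saponification is done before acetylation so that no acetate has to survive hydroxide; the β,β-disubstituted Z enoate should keep its geometry.

Step 18
Reactants: 24 2β-hydroxylabda-8(17),13Z-dien-15-oic acid
Product: 26 2β-acetoxylabda-8(17),13Z-dien-15-oic acid (CNP0255148.1), via mixed acetic anhydride 25 (not isolated)
Conditions: Ac2O, pyridine, DMAP (cat.), CH2Cl2, rt → 40 °C; then aq. NaHCO3/THF; acidify
Reagents that add atoms: acetic anhydride, CC(=O)OC(C)=O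
Why: DMAP-catalysed acetylation of the hindered axial alcohol; the acid is carried through as a mixed anhydride that should hydrolyse back to the free acid in the bicarbonate work-up, which the secondary acetate survives.

Compound list

1 | (4R,6R)-actinol, (4R,6R)-4-hydroxy-2,2,6-trimethylcyclohexan-1-one | O=C1[C@H](C)C[C@@H](O)CC1(C)C | starting material
2 | (4R,6R)-4-(TBDPS-oxy)-2,2,6-trimethylcyclohexan-1-one | O=C1[C@H](C)C[C@@H](O[Si](c2ccccc2)(c2ccccc2)C(C)(C)C)CC1(C)C | intermediate
3 | potassium (4R)-4-(TBDPS-oxy)-2,6,6-trimethylcyclohex-1-en-1-olate | [K+].[O-]C1=C(C)C[C@@H](O[Si](c2ccccc2)(c2ccccc2)C(C)(C)C)CC1(C)C | intermediate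
4 | (4R)-4-(TBDPS-oxy)-2,6,6-trimethylcyclohex-1-en-1-yl trifluoromethanesulfonate | FC(F)(F)S(=O)(=O)OC1=C(C)C[C@@H](O[Si](c2ccccc2)(c2ccccc2)C(C)(C)C)CC1(C)C | intermediate
5 | (3-ethoxy-3-oxopropyl)zinc bromide | CCOC(=O)CC[Zn]Br | starting material
6 | ethyl 3-[(4R)-4-(TBDPS-oxy)-2,6,6-trimethylcyclohex-1-en-1-yl]propanoate | CCOC(=O)CCC1=C(C)C[C@@H](O[Si](c2ccccc2)(c2ccccc2)C(C)(C)C)CC1(C)C | intermediate
7 | methyl acetate | COC(C)=O | starting material
8 | lithium enolate of methyl acetate (lithium 1-methoxyethen-1-olate) | C=C(O[Li])OC | intermediate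
9 | methyl 5-[(4R)-4-(TBDPS-oxy)-2,6,6-trimethylcyclohex-1-en-1-yl]-3-oxopentanoate | COC(=O)CC(=O)CCC1=C(C)C[C@@H](O[Si](c2ccccc2)(c2ccccc2)C(C)(C)C)CC1(C)C | intermediate
10 | methyl 2α-(TBDPS-oxy)-8-oxo-12,13,14,15,16,17-hexanorlabdan-11-oate, (2S,5S,9R,10S); trans-decalin with 5α-H, 10β-methyl, equatorial 9β-ester and equatorial 2α-silyloxy; equally methyl (1R,4aS,7S,8aS)-7-(TBDPS-oxy)-5,5,8a-trimethyl-2-oxodecahydronaphthalene-1-carboxylate | O=C1CC[C@H]2C(C)(C)C[C@H](O[Si](c3ccccc3)(c3ccccc3)C(C)(C)C)C[C@]2(C)[C@H]1C(=O)OC | intermediate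
11 | methyl 8,8-(ethylenedioxy)-2α-(TBDPS-oxy)-12,13,14,15,16,17-hexanorlabdan-11-oate (5α-H, 9α-H, 10β-methyl) | C14(OCCO4)CC[C@H]2C(C)(C)C[C@H](O[Si](c3ccccc3)(c3ccccc3)C(C)(C)C)C[C@]2(C)[C@H]1C(=O)OC | intermediate
12 | 8,8-(ethylenedioxy)-2α-(TBDPS-oxy)-12,13,14,15,16,17-hexanorlabdan-11-ol | C14(OCCO4)CC[C@H]2C(C)(C)C[C@H](O[Si](c3ccccc3)(c3ccccc3)C(C)(C)C)C[C@]2(C)[C@H]1CO | intermediate
13 | 8,8-(ethylenedioxy)-2α-(TBDPS-oxy)-12,13,14,15,16,17-hexanorlabdan-11-al | C14(OCCO4)CC[C@H]2C(C)(C)C[C@H](O[Si](c3ccccc3)(c3ccccc3)C(C)(C)C)C[C@]2(C)[C@H]1C=O | intermediate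
14 | 8,8-(ethylenedioxy)-2α-(TBDPS-oxy)-13,14,15,16,17-pentanorlabd-11-ene (vinyl group on C9, β-equatorial) | C14(OCCO4)CC[C@H]2C(C)(C)C[C@H](O[Si](c3ccccc3)(c3ccccc3)C(C)(C)C)C[C@]2(C)[C@H]1C=C | intermediate
15 | ethyl but-2-ynoate | CC#CC(=O)OCC | starting material
16 | ethyl (Z)-3-iodobut-2-enoate (iodine cis to the ester) | I/C(C)=C\C(=O)OCC | intermediate
17 | 9-[8,8-(ethylenedioxy)-2α-(TBDPS-oxy)-13,14,15,16,17-pentanorlabdan-12-yl]-9-borabicyclo[3.3.1]nonane | C14(OCCO4)CC[C@H]2C(C)(C)C[C@H](O[Si](c3ccccc3)(c3ccccc3)C(C)(C)C)C[C@]2(C)[C@H]1CCB5C6CCCC5CCC6 | intermediate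
18 | ethyl 8,8-(ethylenedioxy)-2α-(TBDPS-oxy)-17-norlabd-13Z-en-15-oate | C14(OCCO4)CC[C@H]2C(C)(C)C[C@H](O[Si](c3ccccc3)(c3ccccc3)C(C)(C)C)C[C@]2(C)[C@H]1CC/C(C)=C\C(=O)OCC | intermediate
19 | ethyl 2α-(TBDPS-oxy)-8-oxo-17-norlabd-13Z-en-15-oate | O=C1CC[C@H]2C(C)(C)C[C@H](O[Si](c3ccccc3)(c3ccccc3)C(C)(C)C)C[C@]2(C)[C@H]1CC/C(C)=C\C(=O)OCC | intermediate
20 | ethyl 2α-(TBDPS-oxy)labda-8(17),13Z-dien-15-oate | C=C1CC[C@H]2C(C)(C)C[C@H](O[Si](c3ccccc3)(c3ccccc3)C(C)(C)C)C[C@]2(C)[C@H]1CC/C(C)=C\C(=O)OCC | intermediate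
21 | ethyl 2α-hydroxylabda-8(17),13Z-dien-15-oate | C=C1CC[C@H]2C(C)(C)C[C@H](O)C[C@]2(C)[C@H]1CC/C(C)=C\C(=O)OCC | intermediate
22 | ethyl 2-oxolabda-8(17),13Z-dien-15-oate | C=C1CC[C@H]2C(C)(C)CC(=O)C[C@]2(C)[C@H]1CC/C(C)=C\C(=O)OCC | intermediate
23 | ethyl 2β-hydroxylabda-8(17),13Z-dien-15-oate (axial hydroxyl) | C=C1CC[C@H]2C(C)(C)C[C@@H](O)C[C@]2(C)[C@H]1CC/C(C)=C\C(=O)OCC | intermediate
24 | 2β-hydroxylabda-8(17),13Z-dien-15-oic acid | C=C1CC[C@H]2C(C)(C)C[C@@H](O)C[C@]2(C)[C@H]1CC/C(C)=C\C(=O)O | intermediate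
25 | acetic 2β-acetoxylabda-8(17),13Z-dien-15-oic anhydride | C=C1CC[C@H]2C(C)(C)C[C@@H](OC(C)=O)C[C@]2(C)[C@H]1CC/C(C)=C\C(=O)OC(C)=O | intermediate
26 | 2β-acetoxylabda-8(17),13Z-dien-15-oic acid, (2R,5S,9S,10S); equally (2Z)-5-[(1S,4aS,7R,8aS)-7-acetoxy-5,5,8a-trimethyl-2-methylidenedecahydronaphthalen-1-yl]-3-methylpent-2-enoic acid | C=C1CC[C@H]2C(C)(C)C[C@@H](OC(C)=O)C[C@]2(C)[C@H]1CC/C(C)=C\C(=O)O | target

Total step count: 18. Longest linear sequence: 17 (steps 1–9 and 11–18, from actinol); step 10 is a one-step side branch.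

Steps most likely to fail

Step 5. What may go wrong: the C10 cation may be captured on the enol oxygen, lose a proton or rearrange; the acid may cleave the silyl ether; and the two alkene faces may be discriminated too weakly. A minor product of wrong-face closure is a diastereomer of 10 and has to be removed before C2 is oxidised in step 15. The fallback sets out from 9 and closes the same bond by oxidative radical cyclisation without acid-generated cations. With Mn(OAc)3·2H2O and Cu(OAc)2·H2O in AcOH, the manganese-bound C9 radical should add 6-endo to C10. The tertiary C5 radical is then oxidised by the divalent copper salt and loses a C6 proton, giving methyl 2α-(TBDPS-oxy)-8-oxo-12,13,14,15,16,17-hexanorlabd-5-en-11-oate F1. Hydrogenation (H2, Pd/C, EtOAc) should add from the α-face, away from the axial C20 and C19 methyl groups, and gives the trans-fused keto ester. The route is rejoined at 10.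

Step 3. What may go wrong: oxidative addition and transmetalation are slow at a triflate flanked by a methyl-bearing and a gem-dimethyl carbon, so that β-hydride loss from the alkylpalladium and simple reduction of the triflate take over. The fallback sets out from 4. A Heck reaction with methyl vinyl ketone (Pd(OAc)2, PPh3, Et3N, DMF, 75 °C) should give (E)-4-[(4R)-4-(TBDPS-oxy)-2,6,6-trimethylcyclohex-1-en-1-yl]but-3-en-2-one F2. Conjugate reduction with [(Ph3P)CuH]6 in wet benzene should touch only the disubstituted enone alkene and give 4-[(4R)-4-(TBDPS-oxy)-2,6,6-trimethylcyclohex-1-en-1-yl]butan-2-one F3. Carboxylation at the methyl group with NaH and dimethyl carbonate in THF at reflux then gives the β-keto ester. The route is rejoined at 9, with 6 bypassed.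

Step 11. What may go wrong: the B-alkyl group next to the congested C9 centre transmetalates slowly and protodeboronates, and the aqueous base lets the iodoenoate or the product drift from Z to E. The fallback sets out from 14 and makes the trisubstituted alkene by syn-carbocupration instead of a stereoretentive coupling. Hydroboration with 9-BBN and oxidation of borane 17 in the flask (NaOH, H2O2) gives 8,8-(ethylenedioxy)-2α-(TBDPS-oxy)-13,14,15,16,17-pentanorlabdan-12-ol F4. I2, PPh3 and imidazole convert it into 12-iodo-8,8-(ethylenedioxy)-2α-(TBDPS-oxy)-13,14,15,16,17-pentanorlabdane F5. Lithium acetylide–ethylenediamine in DMSO displaces the primary iodide to give 8,8-(ethylenedioxy)-2α-(TBDPS-oxy)-15,16,17-trinorlabd-13-yne F6. n-BuLi and then ClCO2Et give ethyl 8,8-(ethylenedioxy)-2α-(TBDPS-oxy)-16,17-dinorlabd-13-yn-15-oate F7. Me2CuLi in THF at −78 °C, with protonation at that temperature, adds methyl and copper to the same side of the triple bond, so that C12 ends cis to the ester. The route is rejoined at 18.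

Further compounds

F1 | step 5 | methyl 2α-(TBDPS-oxy)-8-oxo-12,13,14,15,16,17-hexanorlabd-5-en-11-oate | O=C1CC=C2C(C)(C)C[C@H](O[Si](c3ccccc3)(c3ccccc3)C(C)(C)C)C[C@]2(C)[C@H]1C(=O)OC
F2 | step 3 | (E)-4-[(4R)-4-(TBDPS-oxy)-2,6,6-trimethylcyclohex-1-en-1-yl]but-3-en-2-one | CC(=O)/C=C/C1=C(C)C[C@@H](O[Si](c2ccccc2)(c2ccccc2)C(C)(C)C)CC1(C)C
F3 | step 3 | 4-[(4R)-4-(TBDPS-oxy)-2,6,6-trimethylcyclohex-1-en-1-yl]butan-2-one | CC(=O)CCC1=C(C)C[C@@H](O[Si](c2ccccc2)(c2ccccc2)C(C)(C)C)CC1(C)C
F4 | step 11 | 8,8-(ethylenedioxy)-2α-(TBDPS-oxy)-13,14,15,16,17-pentanorlabdan-12-ol | C14(OCCO4)CC[C@H]2C(C)(C)C[C@H](O[Si](c3ccccc3)(c3ccccc3)C(C)(C)C)C[C@]2(C)[C@H]1CCO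
F5 | step 11 | 12-iodo-8,8-(ethylenedioxy)-2α-(TBDPS-oxy)-13,14,15,16,17-pentanorlabdane | C14(OCCO4)CC[C@H]2C(C)(C)C[C@H](O[Si](c3ccccc3)(c3ccccc3)C(C)(C)C)C[C@]2(C)[C@H]1CCI
F6 | step 11 | 8,8-(ethylenedioxy)-2α-(TBDPS-oxy)-15,16,17-trinorlabd-13-yne | C14(OCCO4)CC[C@H]2C(C)(C)C[C@H](O[Si](c3ccccc3)(c3ccccc3)C(C)(C)C)C[C@]2(C)[C@H]1CCC#C
F7 | step 11 | ethyl 8,8-(ethylenedioxy)-2α-(TBDPS-oxy)-16,17-dinorlabd-13-yn-15-oate | C14(OCCO4)CC[C@H]2C(C)(C)C[C@H](O[Si](c3ccccc3)(c3ccccc3)C(C)(C)C)C[C@]2(C)[C@H]1CCC#CC(=O)OCC
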